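All runs are simulated with made-up constants; the scatter is artificial.

The noon run is all I have to go on.

| flask | starting material | reagent | remark | time |
|---|---|---|---|---|
| noon | 0.65 M | 1.5 equiv | run made earlier |  |
| flask | 1.3 M | 1.50 equiv |  | 25 min |

- noon (time / min: mono adduct / %, double product / %, starting material / %): 0.667: 9.3, 1.1, 84.9; 1.33: 17.7, 3.6, 72.9; 2.50: 20.8, 5.2, 56.0; 4.00: 22.4, 6.9, 41.2; 8.00: 18.3, 15.2, 19.9; 15.0: 10.0, 21.7, 7.8; 25.0: 2.7, 24.1, 2.7

(each reading ± 1 percentage point)

- the moment within 25 min at which there is most mono adduct
- the amount of mono adduct, in percent of the starting material charged, at that time

In the noon run the highest mono adduct reading is 22.4% at 4.00 min, with a scatter of 1 percentage point. I treat mono adduct as the middle of a chain of consecutive steps, made at one rate and used at another, and integrate that rate in closed form. With equal rates, the peak comes when the time equals the clock, one over the rate, and its height is the chain share divided by e. The chain share is the part of the charge that passes through mono adduct, so noon gives a chain share of 60.9% and a rate of 0.250 min⁻¹. As a check, the fall of starting material to 41.2% at noon gives 0.222 min⁻¹, which is close enough for a first picture.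

The flask has the same equivalents, with x, the ratio of c(starting material) to noon's, equal to 2.00. I assume that making speeds up by x and that using keeps noon's rate, which one run cannot test. The integral then puts the peak at the noon time times ln x/(x − 1), and its height at the share times x raised to 1/(1 − x).

In the flask the ladder therefore has these rungs, shortest first:
- The making clock is 2.00 min, while starting material feeds mono adduct.
- The peak comes at 2.77 min, later than that clock.
- The using clock is 4.00 min, later again, so on this reckoning mono adduct is already falling by then.
- The limit is 25 min, far beyond these.

My height is 30.4%.

The forecast says 24.5% at 2.7 min, reasoning that “At 1.3 M the bimolecular steps double in speed, but the leak does not.” Its height is lower than mine.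

The flask gives 28.1% at 2.80 min, and the forecast holds within its margins.

    starting material + reagent → mono adduct + released group (k = 0.00280 M⁻¹ s⁻¹)
    mono adduct → side product (k = 0.00170 s⁻¹)
    reagent + mono adduct → double product + released group (k = 0.00240 M⁻¹ s⁻¹)
    starting material ⇌ dormant form (K = 8.10, k = 0.00150 s⁻¹)

My peak time of 2.77 min lies close to the flask's, while my height stands 2.3 points above it. On the neighbouring flask at 0.78 M, x is 1.20, and the same share gives a height of 24.5%. That neighbouring flask reaches 24.0%.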